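**Retrosynthetic overview**
1. The target is unmasked last from a C2 allyl ester and an aryl triisopropylsilyl ether. The C4 carboxamide comes from aminolysis of a C4 methyl β-keto ester by the preformed side-chain amine (from glycolaldehyde, a propanoate ylide and N-Boc-1,4-diaminobutane).
2. The oxepinone ring is the only ring that is built. It is cut at C2–C3 (conjugate addition) and at C5–C5a (acylation of the arene by a nitrile): a (4+3) annulation of an aryloxy(aryl)acetate (C2, O1, C9a, C5a) with a benzylidene cyanoacetate (C3, C4, C5).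
3. The strategy rests on ring A, a phloroglucinol-type 3,5-dimethoxyphenyl ether. Its two carbons ortho to O1 are equivalent and strongly nucleophilic (C5a is ortho to the C6 methoxy group and para to the C8 methoxy group), and the C5 ketone on C5a is latent in a nitrile carbon on C4.
4. The donor comes in three steps from 4-hydroxymandelic acid: allyl ester, silyl ether, Mitsunobu etherification with 3,5-dimethoxyphenol.
5. C2 and C3 are set in the annulation by a chiral ammonium ion pair; C4, a β-dicarbonyl methine, settles trans to the C3 phenyl group by equilibration.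

Key step: step 4

Remark 1: C4 epimerises by enolisation; the (4R) configuration of the target, with the C4 carbonyl substituent trans to the C3 phenyl group, is assumed to be the thermodynamically preferred one.
Remark 2: the C2 carboxyl group is carried as an allyl ester because it is released at the allyl terminus under neutral conditions, whereas hydroxide at a neopentyl-like C2 alkyl ester would be slow and would expose the C4 enolate to retro-Michael ring opening; as an allyl group does not tolerate radical benzylic bromination, the aryl ether of the donor is made by Mitsunobu reaction of a mandelate.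
Remark 3: the sense of induction of the cinchonidinium salt in step 4 is assumed; should it deliver the (2R,3R) series, the pseudoenantiomeric cinchoninium salt takes its place in the same step.

**Route**

Step 1
Reactants: 1 (RS)-hydroxy(4-hydroxyphenyl)acetic acid (4-hydroxymandelic acid)
Product: 2 prop-2-en-1-yl (RS)-hydroxy(4-hydroxyphenyl)acetate
Conditions: allyl bromide, KHCO3, DMF, rt
Reagents that add atoms: allyl bromide (3-bromoprop-1-ene), C=CCBr
Why: Carboxylate O-alkylation (SN2 esterification): KHCO3 deprotonates only the carboxylic acid, so the phenol and the secondary alcohol should stay untouched.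

Step 2
Reactants: 2 prop-2-en-1-yl (RS)-hydroxy(4-hydroxyphenyl)acetate
Product: 3 prop-2-en-1-yl (RS)-hydroxy{4-[tri(propan-2-yl)silyloxy]phenyl}acetate
Conditions: TIPSCl, imidazole, CH2Cl2, 0 °C to rt
Reagents that add atoms: chlorotri(propan-2-yl)silane (TIPSCl), CC(C)[Si](Cl)(C(C)C)C(C)C
Why: Silyl ether formation: the unhindered, more acidic phenol should be silylated by the bulky chlorosilane far faster than the hindered secondary α-hydroxy ester.

Step 3
Reactants: 3 prop-2-en-1-yl (RS)-hydroxy{4-[tri(propan-2-yl)silyloxy]phenyl}acetate; 4 3,5-dimethoxyphenol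
Product: 5 prop-2-en-1-yl (RS)-(3,5-dimethoxyphenoxy){4-[tri(propan-2-yl)silyloxy]phenyl}acetate
Conditions: PPh3, DIAD, toluene, 0 °C to rt
Reagents that add atoms: none
Why: Mitsunobu etherification: the activated α-hydroxy ester is displaced at carbon by the acidic phenol through its oxygen, and the racemic stereocentre is of no consequence because it becomes a planar enolate in step 4.

Step 4
Reactants: 5 prop-2-en-1-yl (RS)-(3,5-dimethoxyphenoxy){4-[tri(propan-2-yl)silyloxy]phenyl}acetate; 6 methyl (2E)-2-cyano-3-phenylprop-2-enoate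
Product: 9 4-methyl 2-(prop-2-en-1-yl) (2S,3S,4R)-6,8-dimethoxy-5-oxo-3-phenyl-2-{4-[tri(propan-2-yl)silyloxy]phenyl}-2,3,4,5-tetrahydro-1-benzoxepine-2,4-dicarboxylate, via Michael adduct nitrile 7 (not isolated), via ketiminium chloride 8 (not isolated)
Conditions: O-allyl-N-(9-anthracenylmethyl)cinchonidinium bromide (10 mol %), Cs2CO3 (1.5 equiv), toluene, −40 °C; then HCl in Et2O, filtration through MgSO4; ZnCl2, HCl (g), Et2O, 0 °C to rt; then 1 M aq. HCl, THF, 50 °C
Reagents that add atoms: water, O
Why: Proposed new method: solid Cs2CO3 deprotonates racemic 5 at the interface and its planar enolate, ion-paired with the cinchonidinium cation, adds through C2 to the β-carbon of the strongly electrophilic acceptor 6 to give the stabilised cyanoacetate anion of 7 (bond C2–C3); the closest known reaction type is the phase-transfer-catalysed asymmetric Michael addition of ester enolates to electron-poor alkenes, which has not been shown for a fully substituted α-aryloxy-α-aryl enolate adding to an arylidene cyanoacetate. Because neutralising the carbonate liberates water, which would divert the activated nitrile to the primary amide, the acidified solution is dried by passage through MgSO4 before ZnCl2 is added. HCl and ZnCl2 then turn the nitrile of 7 into a nitrilium (imidoyl chloride) carbon that is attacked by the ring A carbon ortho to O1, an intramolecular Houben–Hoesch acylation of the kind known for aryloxy nitriles, which closes the oxepine ring in the 7-exo-dig mode (bond C5–C5a) to 8, and aqueous acid hydrolyses the ketiminium group to the C5 ketone. C2 is controlled by the catalyst cation, which shields one face of the enolate, C3 by the relative topicity of the open transition state, in which the phenyl group of the E-configured acceptor avoids the aryloxy group of the enolate, and C4 by equilibration of the β-keto ester through its enol during the acidic hydrolysis, which should place the ester trans to the C3 phenyl group. The step needs enantio- and diastereoselectivity in the addition, for which the substrate offers only a single enolisable position and an acceptor of fixed geometry so that the catalyst must do the rest, and regioselectivity in the acylation, which the substrate secures: the two carbons ortho to O1 are equivalent by symmetry, the carbon para to O1 is out of reach of the tether, and no other aryl carbon within reach carries an ortho or para oxygen.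

Step 5
Reactants: 10 1,4-dioxane-2,5-diol (glycolaldehyde dimer); 11 ethyl 2-(triphenylphosphoranylidene)propanoate
Product: 12 ethyl (2E)-4-hydroxy-2-methylbut-2-enoate
Conditions: CH2Cl2, 40 °C
Reagents that add atoms: none
Why: Wittig olefination of glycolaldehyde (released from its dimer) with a stabilised α-branched ylide, which should give the (E)-trisubstituted enoate.

Step 6
Reactants: 12 ethyl (2E)-4-hydroxy-2-methylbut-2-enoate
Product: 13 (2E)-4-hydroxy-2-methylbut-2-enoic acid
Conditions: LiOH, THF/H2O, 0 °C to rt; then aq. HCl to pH 2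
Reagents that add atoms: lithium hydroxide, [Li+].[OH-]
Why: Saponification of the ethyl ester; the E geometry keeps the γ-hydroxy acid from lactonising.

Step 7
Reactants: 13 (2E)-4-hydroxy-2-methylbut-2-enoic acid; 14 tert-butyl (4-aminobutyl)carbamate
Product: 15 tert-butyl {4-[(2E)-4-hydroxy-2-methylbut-2-enamido]butyl}carbamate
Conditions: EDC·HCl, HOBt, CH2Cl2, 0 °C to rt
Reagents that add atoms: none
Why: Carbodiimide amide coupling through the hydroxybenzotriazole active ester, in which the primary amine should outcompete the allylic hydroxyl group as acyl acceptor.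

Step 8
Reactants: 15 tert-butyl {4-[(2E)-4-hydroxy-2-methylbut-2-enamido]butyl}carbamate
Product: 16 (2E)-N-(4-aminobutyl)-4-hydroxy-2-methylbut-2-enamide hydrochloride
Conditions: HCl (4 M in 1,4-dioxane), 0 °C to rt
Reagents that add atoms: hydrogen chloride, Cl
Why: Acidolysis of the tert-butyl carbamate; the allylic alcohol, deactivated towards ionisation by the conjugated amide, should persist, and the amine is kept as its hydrochloride.

Step 9
Reactants: 9 4-methyl 2-(prop-2-en-1-yl) (2S,3S,4R)-6,8-dimethoxy-5-oxo-3-phenyl-2-{4-[tri(propan-2-yl)silyloxy]phenyl}-2,3,4,5-tetrahydro-1-benzoxepine-2,4-dicarboxylate; 16 (2E)-N-(4-aminobutyl)-4-hydroxy-2-methylbut-2-enamide hydrochloride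
Product: 17 prop-2-en-1-yl (2S,3S,4R)-4-({4-[(2E)-4-hydroxy-2-methylbut-2-enamido]butyl}carbamoyl)-6,8-dimethoxy-5-oxo-3-phenyl-2-{4-[tri(propan-2-yl)silyloxy]phenyl}-2,3,4,5-tetrahydro-1-benzoxepine-2-carboxylate
Conditions: Et3N, DMAP (0.3 equiv), toluene/1,4-dioxane, 100 °C
Reagents that add atoms: none
Why: DMAP-promoted aminolysis of a β-keto ester, selective for the C4 ester because the C2 allyl ester sits on a fully substituted carbon and the electron-rich, doubly ortho-substituted aryl ketone resists enamine formation, with C4 returning by enolisation to the trans (4R) arrangement.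

Step 10
Reactants: 17 prop-2-en-1-yl (2S,3S,4R)-4-({4-[(2E)-4-hydroxy-2-methylbut-2-enamido]butyl}carbamoyl)-6,8-dimethoxy-5-oxo-3-phenyl-2-{4-[tri(propan-2-yl)silyloxy]phenyl}-2,3,4,5-tetrahydro-1-benzoxepine-2-carboxylate
Product: 18 prop-2-en-1-yl (2S,3S,4R)-4-({4-[(2E)-4-hydroxy-2-methylbut-2-enamido]butyl}carbamoyl)-2-(4-hydroxyphenyl)-6,8-dimethoxy-5-oxo-3-phenyl-2,3,4,5-tetrahydro-1-benzoxepine-2-carboxylate
Conditions: TBAF, AcOH, THF, 0 °C
Reagents that add atoms: none
Why: Fluoride-induced cleavage of the aryl silyl ether, buffered with acetic acid so that the C4–H acidic β-keto amide is not exposed to basic fluoride.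

Step 11
Reactants: 18 prop-2-en-1-yl (2S,3S,4R)-4-({4-[(2E)-4-hydroxy-2-methylbut-2-enamido]butyl}carbamoyl)-2-(4-hydroxyphenyl)-6,8-dimethoxy-5-oxo-3-phenyl-2,3,4,5-tetrahydro-1-benzoxepine-2-carboxylate
Product: 19 (2S,3S,4R)-4-({4-[(2E)-4-hydroxy-2-methylbut-2-enamido]butyl}carbamoyl)-2-(4-hydroxyphenyl)-6,8-dimethoxy-5-oxo-3-phenyl-2,3,4,5-tetrahydro-1-benzoxepine-2-carboxylic acid
Conditions: Pd(PPh3)4 (5 mol %), morpholine, THF, rt; then aq. citric acid
Reagents that add atoms: none
Why: Tsuji–Trost type deallylation: zerovalent palladium ionises the allyl ester to a π-allyl complex and the carboxylate, morpholine traps the allyl unit, and since the reaction takes place at the allyl terminus the congested C2 and the three stereocentres should not be touched.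

**Compound list**
1 | (RS)-hydroxy(4-hydroxyphenyl)acetic acid (4-hydroxymandelic acid) | OC(C(=O)O)c1ccc(O)cc1 | starting material
2 | prop-2-en-1-yl (RS)-hydroxy(4-hydroxyphenyl)acetate | C=CCOC(=O)C(O)c1ccc(O)cc1 | intermediate
3 | prop-2-en-1-yl (RS)-hydroxy{4-[tri(propan-2-yl)silyloxy]phenyl}acetate | C=CCOC(=O)C(O)c1ccc(O[Si](C(C)C)(C(C)C)C(C)C)cc1 | intermediate
4 | 3,5-dimethoxyphenol | COc1cc(O)cc(OC)c1 | starting material
5 | prop-2-en-1-yl (RS)-(3,5-dimethoxyphenoxy){4-[tri(propan-2-yl)silyloxy]phenyl}acetate | C=CCOC(=O)C(Oc1cc(OC)cc(OC)c1)c1ccc(O[Si](C(C)C)(C(C)C)C(C)C)cc1 | intermediate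
6 | methyl (2E)-2-cyano-3-phenylprop-2-enoate | COC(=O)/C(C#N)=C/c1ccccc1 | starting material
7 | 5-methyl 1-(prop-2-en-1-yl) (2S,3S)-4-cyano-2-(3,5-dimethoxyphenoxy)-3-phenyl-2-{4-[tri(propan-2-yl)silyloxy]phenyl}pentanedioate (both C4 epimers) | COc1cc(OC)cc(c1)O[C@](C(=O)OCC=C)(c1ccc(O[Si](C(C)C)(C(C)C)C(C)C)cc1)[C@H](c1ccccc1)C(C#N)C(=O)OC | intermediate (not isolated)
8 | 4-methyl 2-(prop-2-en-1-yl) (2S,3S)-5-iminiumyl-6,8-dimethoxy-3-phenyl-2-{4-[tri(propan-2-yl)silyloxy]phenyl}-2,3,4,5-tetrahydro-1-benzoxepine-2,4-dicarboxylate chloride (C4 epimers) | COc1cc(OC)c2c(c1)O[C@](C(=O)OCC=C)(c1ccc(O[Si](C(C)C)(C(C)C)C(C)C)cc1)[C@H](c1ccccc1)C(C(=O)OC)C2=[NH2+].[Cl-] | intermediate (not isolated)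
9 | 4-methyl 2-(prop-2-en-1-yl) (2S,3S,4R)-6,8-dimethoxy-5-oxo-3-phenyl-2-{4-[tri(propan-2-yl)silyloxy]phenyl}-2,3,4,5-tetrahydro-1-benzoxepine-2,4-dicarboxylate | COc1cc(OC)c2c(c1)O[C@](C(=O)OCC=C)(c1ccc(O[Si](C(C)C)(C(C)C)C(C)C)cc1)[C@H](c1ccccc1)[C@@H](C(=O)OC)C2=O | intermediate
10 | 1,4-dioxane-2,5-diol (glycolaldehyde dimer) | OC1COC(O)CO1 | starting material
11 | ethyl 2-(triphenylphosphoranylidene)propanoate | CCOC(=O)C(C)=P(c1ccccc1)(c1ccccc1)c1ccccc1 | starting material
12 | ethyl (2E)-4-hydroxy-2-methylbut-2-enoate | CCOC(=O)/C(C)=C/CO | intermediate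
13 | (2E)-4-hydroxy-2-methylbut-2-enoic acid | OC(=O)/C(C)=C/CO | intermediate
14 | tert-butyl (4-aminobutyl)carbamate | NCCCCNC(=O)OC(C)(C)C | starting material
15 | tert-butyl {4-[(2E)-4-hydroxy-2-methylbut-2-enamido]butyl}carbamate | CC(C)(C)OC(=O)NCCCCNC(=O)/C(C)=C/CO | intermediate
16 | (2E)-N-(4-aminobutyl)-4-hydroxy-2-methylbut-2-enamide hydrochloride | [NH3+]CCCCNC(=O)/C(C)=C/CO.[Cl-] | intermediate
17 | prop-2-en-1-yl (2S,3S,4R)-4-({4-[(2E)-4-hydroxy-2-methylbut-2-enamido]butyl}carbamoyl)-6,8-dimethoxy-5-oxo-3-phenyl-2-{4-[tri(propan-2-yl)silyloxy]phenyl}-2,3,4,5-tetrahydro-1-benzoxepine-2-carboxylate | COc1cc(OC)c2c(c1)O[C@](C(=O)OCC=C)(c1ccc(O[Si](C(C)C)(C(C)C)C(C)C)cc1)[C@H](c1ccccc1)[C@@H](C(=O)NCCCCNC(=O)/C(C)=C/CO)C2=O | intermediate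
18 | prop-2-en-1-yl (2S,3S,4R)-4-({4-[(2E)-4-hydroxy-2-methylbut-2-enamido]butyl}carbamoyl)-2-(4-hydroxyphenyl)-6,8-dimethoxy-5-oxo-3-phenyl-2,3,4,5-tetrahydro-1-benzoxepine-2-carboxylate | COc1cc(OC)c2c(c1)O[C@](C(=O)OCC=C)(c1ccc(O)cc1)[C@H](c1ccccc1)[C@@H](C(=O)NCCCCNC(=O)/C(C)=C/CO)C2=O | intermediate
19 | (2S,3S,4R)-4-({4-[(2E)-4-hydroxy-2-methylbut-2-enamido]butyl}carbamoyl)-2-(4-hydroxyphenyl)-6,8-dimethoxy-5-oxo-3-phenyl-2,3,4,5-tetrahydro-1-benzoxepine-2-carboxylic acid | COc1cc(OC)c2c(c1)O[C@](C(=O)O)(c1ccc(O)cc1)[C@H](c1ccccc1)[C@@H](C(=O)NCCCCNC(=O)/C(C)=C/CO)C2=O | target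

**Step count and risks**
Total step count: 11. Longest linear sequence: 7 steps (steps 1, 2, 3, 4, 9, 10, 11; the side-chain branch, steps 5 to 8 followed by 9 to 11, is equally long).

Steps most likely to fail:

Step 4 (proposed new method). What may go wrong: poor facial selectivity at the enolate or at the acceptor in the conjugate addition, reversal of the addition before acidification, or interception of the activated nitrile by water so that the ring does not close in the same flask. The fallback sets out from 5 and 6 and comes back at 9. It separates the two bond formations and resolves instead of inducing. 5 and 6 are combined with Cs2CO3 and Bu4NBr in toluene (achiral phase transfer), and after aqueous work-up the racemic Michael adduct F1 is isolated as a mixture of diastereomers and dried. A separate Houben–Hoesch cyclisation (HCl, ZnCl2, Et2O, then aqueous HCl) should give the racemic benzoxepinone F2. The diastereomer with the C2 aryl group cis to the C3 phenyl group is separated by chromatography or crystallisation, and its enantiomers by preparative HPLC on a chiral stationary phase (amylose tris(3,5-dimethylphenylcarbamate)), which gives 9.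

Step 9. What may go wrong: slow acyl transfer at the hindered C4 ester, so that at the temperature needed the hydroxy-enamide amine reacts through its hydroxyl group or stays undissolved as its salt, or the oxepinone opens by retro-Michael reaction through the C4 enolate. The fallback sets out from 9 and 14 and comes back at 17. The side chain is assembled on the core in stages. The simple, lipophilic amine 14 is used in excess (DMAP, toluene, 80 °C), which should give the Boc-protected aminobutyl amide F3. HCl in 1,4-dioxane then removes the carbamate to give the amine hydrochloride F4, and coupling of F4 with acid 13 (EDC·HCl, HOBt, iPr2NEt, CH2Cl2) should give 17.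

Step 11. What may go wrong: transfer of the allyl group from the π-allyl palladium intermediate to the C4 carbon of the β-keto amide or to the phenolate, in place of transfer to morpholine. The fallback sets out from 18 and comes back at 19. It avoids any electrophilic allyl species. RhCl(PPh3)3 with DABCO in aqueous ethanol at 70 °C should isomerise the allyl ester to the prop-1-enyl ester F5, an enol ester that is hydrolysed under the same aqueous conditions to 19.

**Further compounds**
F1 | step 4 | 5-methyl 1-(prop-2-en-1-yl) 4-cyano-2-(3,5-dimethoxyphenoxy)-3-phenyl-2-{4-[tri(propan-2-yl)silyloxy]phenyl}pentanedioate, racemic mixture of diastereomers | COc1cc(OC)cc(c1)OC(C(=O)OCC=C)(c1ccc(O[Si](C(C)C)(C(C)C)C(C)C)cc1)C(c1ccccc1)C(C#N)C(=O)OC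
F2 | step 4 | 4-methyl 2-(prop-2-en-1-yl) 6,8-dimethoxy-5-oxo-3-phenyl-2-{4-[tri(propan-2-yl)silyloxy]phenyl}-2,3,4,5-tetrahydro-1-benzoxepine-2,4-dicarboxylate, racemic mixture of diastereomers that contains the racemate of 9 | COc1cc(OC)c2c(c1)OC(C(=O)OCC=C)(c1ccc(O[Si](C(C)C)(C(C)C)C(C)C)cc1)C(c1ccccc1)C(C(=O)OC)C2=O
F3 | step 9 | prop-2-en-1-yl (2S,3S,4R)-4-({4-[(tert-butoxycarbonyl)amino]butyl}carbamoyl)-6,8-dimethoxy-5-oxo-3-phenyl-2-{4-[tri(propan-2-yl)silyloxy]phenyl}-2,3,4,5-tetrahydro-1-benzoxepine-2-carboxylate | COc1cc(OC)c2c(c1)O[C@](C(=O)OCC=C)(c1ccc(O[Si](C(C)C)(C(C)C)C(C)C)cc1)[C@H](c1ccccc1)[C@@H](C(=O)NCCCCNC(=O)OC(C)(C)C)C2=O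
F4 | step 9 | prop-2-en-1-yl (2S,3S,4R)-4-[(4-aminobutyl)carbamoyl]-6,8-dimethoxy-5-oxo-3-phenyl-2-{4-[tri(propan-2-yl)silyloxy]phenyl}-2,3,4,5-tetrahydro-1-benzoxepine-2-carboxylate hydrochloride | COc1cc(OC)c2c(c1)O[C@](C(=O)OCC=C)(c1ccc(O[Si](C(C)C)(C(C)C)C(C)C)cc1)[C@H](c1ccccc1)[C@@H](C(=O)NCCCC[NH3+])C2=O.[Cl-]
F5 | step 11 | prop-1-en-1-yl (2S,3S,4R)-4-({4-[(2E)-4-hydroxy-2-methylbut-2-enamido]butyl}carbamoyl)-2-(4-hydroxyphenyl)-6,8-dimethoxy-5-oxo-3-phenyl-2,3,4,5-tetrahydro-1-benzoxepine-2-carboxylate (E/Z mixture at the enol ester) | COc1cc(OC)c2c(c1)O[C@](C(=O)OC=CC)(c1ccc(O)cc1)[C@H](c1ccccc1)[C@@H](C(=O)NCCCCNC(=O)/C(C)=C/CO)C2=O
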